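The route rests on the butyrolactone ring (O1, C2 carbonyl, C3, C4, C5). C4, which carries the benzyl group of ring A (the phenol ring of the open diol unit), sits between C3 and C5; with O1 deleted and the C3 benzyl group removed these are the two diastereotopic CH2 arms of a 3-substituted cyclobutanone. A catalytic asymmetric Baeyer–Villiger oxidation inserts O1, forms the O1–C5 bond, closes the lactone and fixes C4 in one operation. Its precursor is a cyclobutanone carrying the protected diarylpropanediol unit (magnesium-catalysed anti aldol). The lactone is then benzylated at C3, trans to C4, with a phenylcoumaran bromide made from the same acyl oxazolidinone by syn aldol and acid-mediated ring closure.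

Key step: step 8

Labels: ring B is the benzo ring of the dihydrobenzofuran; ring G is either 4-hydroxy-3-methoxyphenyl ring; TIPS = triisopropylsilyl, TBS = tert-butyldimethylsilyl, TMS = trimethylsilyl.
Assumption: compounds 1, 5, 8 and 13 are taken as catalogue compounds.

Step 1
Reactants: 1 2-(2-hydroxy-3-methoxyphenyl)acetic acid
Product: 2 2-(5-bromo-2-hydroxy-3-methoxyphenyl)acetic acid
Conditions: NBS (1.05 equiv), MeCN, 0 °C → rt
Reagents that add atoms: N-bromosuccinimide, O=C1CCC(=O)N1Br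
Why: Electrophilic aromatic bromination: the free phenol directs to its para position, the only unsubstituted site ortho or para to it, so bromine should enter at C5 only.

Step 2
Reactants: 2 2-(5-bromo-2-hydroxy-3-methoxyphenyl)acetic acid
Product: 4 2-[5-bromo-3-methoxy-2-(TIPS-oxy)phenyl]acetic acid, via bis-silylated ester 3 (not isolated)
Conditions: TIPSOTf (2.3 equiv), 2,6-lutidine, CH2Cl2, 0 °C → rt; then AcOH/THF/H2O, rt
Reagents that add atoms: triisopropylsilyl trifluoromethanesulfonate, CC(C)[Si](OS(=O)(=O)C(F)(F)F)(C(C)C)C(C)C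
Why: Silyl triflate silylation of the hindered phenol (the acid is silylated too) followed by selective solvolysis of the labile silyl ester, which the aryl TIPS ether survives.

Step 3
Reactants: 4 2-[5-bromo-3-methoxy-2-(TIPS-oxy)phenyl]acetic acid; 5 (S)-4-benzyl-1,3-oxazolidin-2-one
Product: 7 (S)-4-benzyl-3-{2-[5-bromo-3-methoxy-2-(TIPS-oxy)phenyl]acetyl}-1,3-oxazolidin-2-one, via mixed pivalic anhydride 6 (not isolated)
Conditions: PivCl, Et3N, THF, −20 °C; then 5, LiCl, −20 °C → rt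
Reagents that add atoms: none
Why: N-Acylation of the oxazolidinone through the mixed pivalic anhydride under the LiCl/Et3N protocol, a standard entry to Evans imides from arylacetic acids.

Step 4
Reactants: 7 (S)-4-benzyl-3-{2-[5-bromo-3-methoxy-2-(TIPS-oxy)phenyl]acetyl}-1,3-oxazolidin-2-one; 8 4-(TBS-oxy)-3-methoxybenzaldehyde
Product: 10 (S)-4-benzyl-3-{(2R,3S)-2-[5-bromo-3-methoxy-2-(TIPS-oxy)phenyl]-3-hydroxy-3-[3-methoxy-4-(TBS-oxy)phenyl]propanoyl}-1,3-oxazolidin-2-one (anti adduct), via trimethylsilyl ether 9 (not isolated)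
Conditions: MgCl2 (20 mol%), Et3N, TMSCl, EtOAc, rt; then TFA (cat.), MeOH, 0 °C
Reagents that add atoms: none
Why: Magnesium-halide-catalysed direct anti aldol of an N-acyl oxazolidinone with a non-enolisable aromatic aldehyde: soft enolisation gives the chelated Z enolate, the aldehyde adds to the face away from the auxiliary benzyl group through a boat-like transition state and TMSCl silylates the aldolate (turnover, no retro-aldol), which sets C2 (R) and C3 (S) of the chain in the anti relationship.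

Step 5
Reactants: 10 anti aldol adduct
Product: 11 (1S,2S)-2-[5-bromo-3-methoxy-2-(TIPS-oxy)phenyl]-1-[3-methoxy-4-(TBS-oxy)phenyl]propane-1,3-diol
Conditions: LiBH4, MeOH (2 equiv), THF, 0 °C
Reagents that add atoms: none
Why: Reductive cleavage of the imide by LiBH4 gives the primary alcohol and returns the auxiliary without touching the aryl bromide or the silyl ethers; the chain carbon next to ring A keeps its geometry and is S only by the change in substituent priority.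

Step 6
Reactants: 11 (1S,2S)-diol
Product: 12 (1S,2S)-1,3-bis(TBS-oxy)-2-[5-bromo-3-methoxy-2-(TIPS-oxy)phenyl]-1-[3-methoxy-4-(TBS-oxy)phenyl]propane
Conditions: TBSOTf (2.4 equiv), 2,6-lutidine, CH2Cl2, −78 → 0 °C
Reagents that add atoms: tert-butyldimethylsilyl trifluoromethanesulfonate, CC(C)(C)[Si](C)(C)OS(=O)(=O)C(F)(F)F
Why: Silyl triflate/2,6-lutidine silylation caps the primary and the hindered benzylic hydroxyl in one operation under non-acidic conditions.

Step 7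
Reactants: 12 protected ring A aryl bromide; 13 3-(bromomethyl)cyclobutan-1-one
Product: 15 3-{3-[(1S,2S)-1,3-bis(TBS-oxy)-1-(3-methoxy-4-TBS-oxyphenyl)propan-2-yl]-5-methoxy-4-(TIPS-oxy)benzyl}cyclobutan-1-one, via alkylzinc bromide 14 (not isolated)
Conditions: 13, Zn dust, LiCl, THF, 40 °C; then 12, Pd(OAc)2 (3 mol%), SPhos (6 mol%), THF, 50 °C
Reagents that add atoms: none
Why: Negishi coupling: zinc inserts into the primary C–Br bond of 13 (alkylzinc halides tolerate ketones) and zerovalent palladium with SPhos joins alkylzinc 14 to the aryl bromide, whose two ortho positions are unsubstituted.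

Step 8
Reactants: 15 3-(arylmethyl)cyclobutanone
Product: 17 (R)-4-{3-[(1S,2S)-1,3-bis(TBS-oxy)-1-(3-methoxy-4-TBS-oxyphenyl)propan-2-yl]-5-methoxy-4-(TIPS-oxy)benzyl}dihydrofuran-2(3H)-one, via Criegee adduct 16 (not isolated)
Conditions: Sc(OTf)3 (10 mol%), chiral proline-derived N,N'-dioxide bis(2,6-diisopropylanilide) ligand (12 mol%; antipode that delivers the 4R lactone), m-CPBA (1.2 equiv), EtOAc, −20 °C
Reagents that add atoms: 3-chloroperoxybenzoic acid, OOC(=O)c1cccc(Cl)c1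
Why: Baeyer–Villiger oxidation: the peracid adds to the strained ketone bound to the chiral scandium N,N'-dioxide complex to give Criegee adduct 16, then one ring CH2 shifts from the former carbonyl carbon to the proximal peroxide oxygen as 3-chlorobenzoate leaves, which makes the O1–C5 bond. The closest known reaction type is the catalytic asymmetric Baeyer–Villiger desymmetrisation of prochiral 3-substituted cyclobutanones, 3-benzyl members included, as used for lignan lactones. The five-membered lactone is closed by ring expansion (1,2-shift of C5 to oxygen with retention at the migrating carbon), not by an open-chain cyclisation. No bond is formed at C4: its R configuration results from the catalyst choosing which of the two diastereotopic CH2 groups migrates. The step needs chemoselectivity for the ketone over the electron-rich arenes and the four silyl ethers, which the ring strain of the cyclobutanone should secure at −20 °C; regiochemistry is not an issue because both possible migrating groups are CH2, and the existing stereocentres are remote, so the catalyst alone should set the sense.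

Step 9
Reactants: 7 (S)-4-benzyl-3-{2-[5-bromo-3-methoxy-2-(TIPS-oxy)phenyl]acetyl}-1,3-oxazolidin-2-one; 8 4-(TBS-oxy)-3-methoxybenzaldehyde
Product: 19 (S)-4-benzyl-3-{(2S,3S)-2-[5-bromo-3-methoxy-2-(TIPS-oxy)phenyl]-3-hydroxy-3-[3-methoxy-4-(TBS-oxy)phenyl]propanoyl}-1,3-oxazolidin-2-one (syn adduct), via boron enolate 18 (not isolated)
Conditions: Bu2BOTf, iPr2NEt, CH2Cl2, −78 → 0 °C; then 8, −78 → 0 °C; pH 7 buffer, MeOH, 30% H2O2, 0 °C
Reagents that add atoms: none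
Why: Evans syn aldol: the Z dibutylboron enolate 18 reacts through a closed Zimmerman–Traxler chair with the auxiliary carbonyl turned away from boron, so the aldehyde adds to the enolate face opposite to that used in step 4 and the (2S,3S) syn adduct should form.

Step 10
Reactants: 19 syn aldol adduct
Product: 20 (1S,2R)-2-[5-bromo-3-methoxy-2-(TIPS-oxy)phenyl]-1-[3-methoxy-4-(TBS-oxy)phenyl]propane-1,3-diol
Conditions: LiBH4, MeOH (2 equiv), THF, 0 °C
Reagents that add atoms: none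
Why: Reductive cleavage of the imide by LiBH4 as in step 5; the carbon bearing ring B becomes R by the priority change and the benzylic carbinol stays S.

Step 11
Reactants: 20 (1S,2R)-diol
Product: 22 4-[(2S,3R)-5-bromo-3-(hydroxymethyl)-7-methoxy-2,3-dihydro-1-benzofuran-2-yl]-2-methoxyphenol, via bisphenol tetraol 21 (not isolated)
Conditions: TBAF (2.2 equiv), THF, 0 °C; then TsOH·H2O (2.5 equiv), 0 °C → rt
Reagents that add atoms: none
Why: Fluoride frees both phenols, then acid ionises the 4-hydroxybenzylic alcohol to a quinone-methide-type cation that the ring B phenol traps in a 5-exo closure (biomimetic phenylcoumaran formation), a reversible process that should settle on the more stable trans dihydrobenzofuran, so C2 becomes S next to the untouched C3 (R).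

Step 12
Reactants: 22 trans-dihydrobenzofuran phenol alcohol
Product: 23 (2S,3R)-5-bromo-3-(TBS-oxymethyl)-7-methoxy-2-[3-methoxy-4-(TBS-oxy)phenyl]-2,3-dihydro-1-benzofuran
Conditions: TBSCl (2.5 equiv), imidazole, DMF, rt
Reagents that add atoms: tert-butyldimethylsilyl chloride, CC(C)(C)[Si](C)(C)Cl
Why: Standard TBSCl/imidazole silylation protects the phenol and the primary alcohol for the organometallic steps that follow.

Step 13
Reactants: 23 bis-TBS aryl bromide
Product: 24 {(2S,3R)-3-(TBS-oxymethyl)-7-methoxy-2-[3-methoxy-4-(TBS-oxy)phenyl]-2,3-dihydro-1-benzofuran-5-yl}methanol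
Conditions: Bu3SnCH2OH, Pd(PPh3)4 (5 mol%), 1,4-dioxane, 90 °C
Reagents that add atoms: (tributylstannyl)methanol, CCCC[Sn](CCCC)(CCCC)CO
Why: Stille coupling with (tributylstannyl)methanol transfers the hydroxymethyl group to the aryl bromide under neutral conditions that spare the silyl ethers and the benzylic ether of the dihydrobenzofuran.

Step 14
Reactants: 24 benzylic alcohol
Product: 25 (2S,3R)-5-(bromomethyl)-3-(TBS-oxymethyl)-7-methoxy-2-[3-methoxy-4-(TBS-oxy)phenyl]-2,3-dihydro-1-benzofuran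
Conditions: CBr4, PPh3, CH2Cl2, 0 °C
Reagents that add atoms: carbon tetrabromide, BrC(Br)(Br)Br
Why: Appel bromination turns the electron-rich benzylic alcohol into the bromide under neutral conditions; the reactive bromide is used directly.

Step 15
Reactants: 17 (R)-4-(arylmethyl)butyrolactone; 25 benzylic bromide
Product: 27 (3R,4R)-3-({(2S,3R)-3-(TBS-oxymethyl)-7-methoxy-2-[3-methoxy-4-(TBS-oxy)phenyl]-2,3-dihydro-1-benzofuran-5-yl}methyl)-4-{3-[(1S,2S)-1,3-bis(TBS-oxy)-1-(3-methoxy-4-TBS-oxyphenyl)propan-2-yl]-5-methoxy-4-(TIPS-oxy)benzyl}dihydrofuran-2(3H)-one, via lithium enolate 26 (not isolated)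
Conditions: LiHMDS (1.1 equiv), THF, −78 °C; then 25, DMPU, −78 → −40 °C
Reagents that add atoms: none
Why: Alkylation of lactone lithium enolate 26 with the benzylic bromide: the electrophile approaches the enolate face anti to the C4 benzyl group, the established route to trans-α,β-dibenzylbutyrolactones, which sets C3 (R).

Step 16
Reactants: 27 hexasilylated lactone
Product: 28 (3R,4R)-4-{3-[(1S,2S)-1,3-dihydroxy-1-(4-hydroxy-3-methoxyphenyl)propan-2-yl]-4-hydroxy-5-methoxybenzyl}-3-{[(2S,3R)-2-(4-hydroxy-3-methoxyphenyl)-3-(hydroxymethyl)-7-methoxy-2,3-dihydro-1-benzofuran-5-yl]methyl}dihydrofuran-2(3H)-one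
Conditions: TBAF (8 equiv), AcOH (8 equiv), THF, 0 °C → rt
Reagents that add atoms: none
Why: Fluoride-mediated global desilylation buffered with AcOH removes the five TBS groups and the TIPS group without opening or epimerising the lactone and without acid that could ionise the benzylic alcohol beside the free ring A phenol.

Compound list
1 | 2-(2-hydroxy-3-methoxyphenyl)acetic acid | COc1cccc(CC(=O)O)c1O | starting material
2 | 2-(5-bromo-2-hydroxy-3-methoxyphenyl)acetic acid | COc1cc(Br)cc(CC(=O)O)c1O | intermediate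
3 | triisopropylsilyl 2-[5-bromo-3-methoxy-2-(TIPS-oxy)phenyl]acetate | COc1cc(Br)cc(CC(=O)O[Si](C(C)C)(C(C)C)C(C)C)c1O[Si](C(C)C)(C(C)C)C(C)C | intermediate
4 | 2-[5-bromo-3-methoxy-2-(TIPS-oxy)phenyl]acetic acid | COc1cc(Br)cc(CC(=O)O)c1O[Si](C(C)C)(C(C)C)C(C)C | intermediate
5 | (S)-4-benzyl-1,3-oxazolidin-2-one | O=C1N[C@@H](Cc2ccccc2)CO1 | starting material
6 | 2-[5-bromo-3-methoxy-2-(TIPS-oxy)phenyl]acetic pivalic anhydride | COc1cc(Br)cc(CC(=O)OC(=O)C(C)(C)C)c1O[Si](C(C)C)(C(C)C)C(C)C | intermediate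
7 | (S)-4-benzyl-3-{2-[5-bromo-3-methoxy-2-(TIPS-oxy)phenyl]acetyl}-1,3-oxazolidin-2-one | COc1cc(Br)cc(CC(=O)N2C(=O)OC[C@@H]2Cc2ccccc2)c1O[Si](C(C)C)(C(C)C)C(C)C | intermediate
8 | 4-(tert-butyldimethylsilyloxy)-3-methoxybenzaldehyde | COc1cc(C=O)ccc1O[Si](C)(C)C(C)(C)C | starting material
9 | 3-O-trimethylsilyl ether of anti adduct 10 | COc1cc([C@@H](O[Si](C)(C)C)[C@H](C(=O)N2C(=O)OC[C@@H]2Cc2ccccc2)c2cc(Br)cc(OC)c2O[Si](C(C)C)(C(C)C)C(C)C)ccc1O[Si](C)(C)C(C)(C)C | intermediate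
10 | (S)-4-benzyl-3-{(2R,3S)-2-[5-bromo-3-methoxy-2-(TIPS-oxy)phenyl]-3-hydroxy-3-[3-methoxy-4-(TBS-oxy)phenyl]propanoyl}-1,3-oxazolidin-2-one | COc1cc([C@@H](O)[C@H](C(=O)N2C(=O)OC[C@@H]2Cc2ccccc2)c2cc(Br)cc(OC)c2O[Si](C(C)C)(C(C)C)C(C)C)ccc1O[Si](C)(C)C(C)(C)C | intermediate
11 | (1S,2S)-2-[5-bromo-3-methoxy-2-(TIPS-oxy)phenyl]-1-[3-methoxy-4-(TBS-oxy)phenyl]propane-1,3-diol | COc1cc([C@@H](O)[C@H](CO)c2cc(Br)cc(OC)c2O[Si](C(C)C)(C(C)C)C(C)C)ccc1O[Si](C)(C)C(C)(C)C | intermediate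
12 | (1S,2S)-1,3-bis(TBS-oxy)-2-[5-bromo-3-methoxy-2-(TIPS-oxy)phenyl]-1-[3-methoxy-4-(TBS-oxy)phenyl]propane | COc1cc([C@@H](O[Si](C)(C)C(C)(C)C)[C@H](CO[Si](C)(C)C(C)(C)C)c2cc(Br)cc(OC)c2O[Si](C(C)C)(C(C)C)C(C)C)ccc1O[Si](C)(C)C(C)(C)C | intermediate
13 | 3-(bromomethyl)cyclobutan-1-one | O=C1CC(CBr)C1 | starting material
14 | [(3-oxocyclobutyl)methyl]zinc bromide | O=C1CC(C[Zn]Br)C1 | intermediate
15 | 3-{3-[(1S,2S)-1,3-bis(TBS-oxy)-1-(3-methoxy-4-TBS-oxyphenyl)propan-2-yl]-5-methoxy-4-(TIPS-oxy)benzyl}cyclobutan-1-one | COc1cc([C@@H](O[Si](C)(C)C(C)(C)C)[C@H](CO[Si](C)(C)C(C)(C)C)c2cc(CC3CC(=O)C3)cc(OC)c2O[Si](C(C)C)(C(C)C)C(C)C)ccc1O[Si](C)(C)C(C)(C)C | intermediate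
16 | Criegee adduct of 15: 1-hydroxy-1-(3-chlorobenzoylperoxy)cyclobutane | COc1cc([C@@H](O[Si](C)(C)C(C)(C)C)[C@H](CO[Si](C)(C)C(C)(C)C)c2cc(CC3CC(O)(OOC(=O)c4cccc(Cl)c4)C3)cc(OC)c2O[Si](C(C)C)(C(C)C)C(C)C)ccc1O[Si](C)(C)C(C)(C)C | intermediate
17 | (R)-4-{3-[(1S,2S)-1,3-bis(TBS-oxy)-1-(3-methoxy-4-TBS-oxyphenyl)propan-2-yl]-5-methoxy-4-(TIPS-oxy)benzyl}dihydrofuran-2(3H)-one | COc1cc([C@@H](O[Si](C)(C)C(C)(C)C)[C@H](CO[Si](C)(C)C(C)(C)C)c2cc(C[C@H]3COC(=O)C3)cc(OC)c2O[Si](C(C)C)(C(C)C)C(C)C)ccc1O[Si](C)(C)C(C)(C)C | intermediate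
18 | (Z)-dibutylboron enolate of imide 7 | CCCCB(CCCC)O/C(=C\c1cc(Br)cc(OC)c1O[Si](C(C)C)(C(C)C)C(C)C)N1C(=O)OC[C@@H]1Cc1ccccc1 | intermediate
19 | (S)-4-benzyl-3-{(2S,3S)-2-[5-bromo-3-methoxy-2-(TIPS-oxy)phenyl]-3-hydroxy-3-[3-methoxy-4-(TBS-oxy)phenyl]propanoyl}-1,3-oxazolidin-2-one | COc1cc([C@@H](O)[C@@H](C(=O)N2C(=O)OC[C@@H]2Cc2ccccc2)c2cc(Br)cc(OC)c2O[Si](C(C)C)(C(C)C)C(C)C)ccc1O[Si](C)(C)C(C)(C)C | intermediate
20 | (1S,2R)-2-[5-bromo-3-methoxy-2-(TIPS-oxy)phenyl]-1-[3-methoxy-4-(TBS-oxy)phenyl]propane-1,3-diol | COc1cc([C@@H](O)[C@@H](CO)c2cc(Br)cc(OC)c2O[Si](C(C)C)(C(C)C)C(C)C)ccc1O[Si](C)(C)C(C)(C)C | intermediate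
21 | (1S,2R)-2-(5-bromo-2-hydroxy-3-methoxyphenyl)-1-(4-hydroxy-3-methoxyphenyl)propane-1,3-diol | COc1cc([C@@H](O)[C@@H](CO)c2cc(Br)cc(OC)c2O)ccc1O | intermediate
22 | 4-[(2S,3R)-5-bromo-3-(hydroxymethyl)-7-methoxy-2,3-dihydro-1-benzofuran-2-yl]-2-methoxyphenol | Brc1cc(OC)c2c(c1)[C@H](CO)[C@@H](c1ccc(O)c(OC)c1)O2 | intermediate
23 | (2S,3R)-5-bromo-3-(TBS-oxymethyl)-7-methoxy-2-[3-methoxy-4-(TBS-oxy)phenyl]-2,3-dihydro-1-benzofuran | Brc1cc(OC)c2c(c1)[C@H](CO[Si](C)(C)C(C)(C)C)[C@@H](c1ccc(O[Si](C)(C)C(C)(C)C)c(OC)c1)O2 | intermediate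
24 | {(2S,3R)-3-(TBS-oxymethyl)-7-methoxy-2-[3-methoxy-4-(TBS-oxy)phenyl]-2,3-dihydro-1-benzofuran-5-yl}methanol | OCc1cc(OC)c2c(c1)[C@H](CO[Si](C)(C)C(C)(C)C)[C@@H](c1ccc(O[Si](C)(C)C(C)(C)C)c(OC)c1)O2 | intermediate
25 | (2S,3R)-5-(bromomethyl)-3-(TBS-oxymethyl)-7-methoxy-2-[3-methoxy-4-(TBS-oxy)phenyl]-2,3-dihydro-1-benzofuran | BrCc1cc(OC)c2c(c1)[C@H](CO[Si](C)(C)C(C)(C)C)[C@@H](c1ccc(O[Si](C)(C)C(C)(C)C)c(OC)c1)O2 | intermediate
26 | lithium enolate of lactone 17 | COc1cc([C@@H](O[Si](C)(C)C(C)(C)C)[C@H](CO[Si](C)(C)C(C)(C)C)c2cc(C[C@H]3COC(O[Li])=C3)cc(OC)c2O[Si](C(C)C)(C(C)C)C(C)C)ccc1O[Si](C)(C)C(C)(C)C | intermediate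
27 | hexasilylated target: (3R,4R) lactone with five TBS ethers and the ring A TIPS ether | COc1cc([C@@H](O[Si](C)(C)C(C)(C)C)[C@H](CO[Si](C)(C)C(C)(C)C)c2cc(C[C@H]3COC(=O)[C@@H]3Cc3cc(OC)c4c(c3)[C@H](CO[Si](C)(C)C(C)(C)C)[C@@H](c3ccc(O[Si](C)(C)C(C)(C)C)c(OC)c3)O4)cc(OC)c2O[Si](C(C)C)(C(C)C)C(C)C)ccc1O[Si](C)(C)C(C)(C)C | intermediate
28 | (3R,4R)-4-{3-[(1S,2S)-1,3-dihydroxy-1-(4-hydroxy-3-methoxyphenyl)propan-2-yl]-4-hydroxy-5-methoxybenzyl}-3-{[(2S,3R)-2-(4-hydroxy-3-methoxyphenyl)-3-(hydroxymethyl)-7-methoxy-2,3-dihydro-1-benzofuran-5-yl]methyl}dihydrofuran-2(3H)-one | COc1cc([C@@H](O)[C@H](CO)c2cc(C[C@H]3COC(=O)[C@@H]3Cc3cc(OC)c4c(c3)[C@H](CO)[C@@H](c3ccc(O)c(OC)c3)O4)cc(OC)c2O)ccc1O | target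

Total step count: 16. Longest linear sequence: 11 steps (steps 1–3 and 9–16).

Steps most likely to fail

Step 8. The catalyst may discriminate poorly between the two diastereotopic CH2 groups of this large, Lewis-basic substrate, which would give C4 epimers that differ only at a remote centre and are hard to separate. The Lewis acid may also ionise the benzylic silyl ether. The fallback sets out from 12 and returns at 17, taking C4 from the chiral pool instead of from catalyst control. The known (S)-4-(hydroxymethyl)dihydrofuran-2(3H)-one is converted with I2, PPh3 and imidazole into (R)-4-(iodomethyl)dihydrofuran-2(3H)-one F1. Zinc insertion (Zn dust, LiCl, THF) gives {[(R)-5-oxotetrahydrofuran-3-yl]methyl}zinc iodide F2. Negishi coupling of F2 with 12 (Pd(OAc)2, SPhos, THF) gives 17, and the route continues with step 15.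

Step 4. The anti selectivity may erode, because the acidic α-aryl imide can be silylated to a ketene N,O-acetal that adds outside the magnesium chelate, and the aldolate can revert before it is silylated. The fallback sets out from 4 and returns at 12. Acid 4 is acylated onto (R)-4-benzyl-1,3-oxazolidin-2-one as in step 3 to give the imide with the mirror-image auxiliary F3. The boron syn aldol of step 9 with 8 gives the (2R,3R) syn adduct F4, and LiBH4 gives the (1R,2S)-diol F5. TBSCl and imidazole silylate the primary hydroxyl selectively to give F6. A Mitsunobu reaction (4-nitrobenzoic acid, DIAD, PPh3) inverts the benzylic carbinol to the (1S,2S) 4-nitrobenzoate F7. LiBH4 cleaves the ester to the (1S,2S) alcohol F8, and TBSOTf with 2,6-lutidine then gives 12.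

Step 7. Zinc insertion may be incomplete, the keto-alkylzinc reagent may decompose (self-condensation or ring opening), and oxidative addition to the electron-rich aryl bromide may be slow. The fallback sets out from 12 and returns at 15. Stille coupling of 12 with allyltributylstannane (Pd(PPh3)4, toluene, 100 °C) gives the allylarene F9. A [2+2] cycloaddition with dichloroketene (Cl3CCOCl, zinc–copper couple, Et2O/DME) gives the 2,2-dichlorocyclobutanone F10 as a mixture of epimers at the ring carbon. Zn in AcOH removes both chlorine atoms and gives 15.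

Further compounds
F1 | step 8 | (R)-4-(iodomethyl)dihydrofuran-2(3H)-one | IC[C@H]1COC(=O)C1
F2 | step 8 | {[(R)-5-oxotetrahydrofuran-3-yl]methyl}zinc iodide | I[Zn]C[C@H]1COC(=O)C1
F3 | step 4 | (R)-4-benzyl-3-{2-[5-bromo-3-methoxy-2-(TIPS-oxy)phenyl]acetyl}-1,3-oxazolidin-2-one | COc1cc(Br)cc(CC(=O)N2C(=O)OC[C@H]2Cc2ccccc2)c1O[Si](C(C)C)(C(C)C)C(C)C
F4 | step 4 | (R)-4-benzyl-3-{(2R,3R)-2-[5-bromo-3-methoxy-2-(TIPS-oxy)phenyl]-3-hydroxy-3-[3-methoxy-4-(TBS-oxy)phenyl]propanoyl}-1,3-oxazolidin-2-one | COc1cc([C@H](O)[C@H](C(=O)N2C(=O)OC[C@H]2Cc2ccccc2)c2cc(Br)cc(OC)c2O[Si](C(C)C)(C(C)C)C(C)C)ccc1O[Si](C)(C)C(C)(C)C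
F5 | step 4 | (1R,2S)-2-[5-bromo-3-methoxy-2-(TIPS-oxy)phenyl]-1-[3-methoxy-4-(TBS-oxy)phenyl]propane-1,3-diol | COc1cc([C@H](O)[C@H](CO)c2cc(Br)cc(OC)c2O[Si](C(C)C)(C(C)C)C(C)C)ccc1O[Si](C)(C)C(C)(C)C
F6 | step 4 | (1R,2S)-2-[5-bromo-3-methoxy-2-(TIPS-oxy)phenyl]-3-(TBS-oxy)-1-[3-methoxy-4-(TBS-oxy)phenyl]propan-1-ol | COc1cc([C@H](O)[C@H](CO[Si](C)(C)C(C)(C)C)c2cc(Br)cc(OC)c2O[Si](C(C)C)(C(C)C)C(C)C)ccc1O[Si](C)(C)C(C)(C)C
F7 | step 4 | (1S,2S)-2-[5-bromo-3-methoxy-2-(TIPS-oxy)phenyl]-3-(TBS-oxy)-1-[3-methoxy-4-(TBS-oxy)phenyl]propyl 4-nitrobenzoate | COc1cc([C@@H](OC(=O)c2ccc([N+](=O)[O-])cc2)[C@H](CO[Si](C)(C)C(C)(C)C)c2cc(Br)cc(OC)c2O[Si](C(C)C)(C(C)C)C(C)C)ccc1O[Si](C)(C)C(C)(C)C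
F8 | step 4 | (1S,2S)-2-[5-bromo-3-methoxy-2-(TIPS-oxy)phenyl]-3-(TBS-oxy)-1-[3-methoxy-4-(TBS-oxy)phenyl]propan-1-ol | COc1cc([C@@H](O)[C@H](CO[Si](C)(C)C(C)(C)C)c2cc(Br)cc(OC)c2O[Si](C(C)C)(C(C)C)C(C)C)ccc1O[Si](C)(C)C(C)(C)C
F9 | step 7 | (1S,2S)-2-[5-allyl-3-methoxy-2-(TIPS-oxy)phenyl]-1,3-bis(TBS-oxy)-1-[3-methoxy-4-(TBS-oxy)phenyl]propane | COc1cc([C@@H](O[Si](C)(C)C(C)(C)C)[C@H](CO[Si](C)(C)C(C)(C)C)c2cc(CC=C)cc(OC)c2O[Si](C(C)C)(C(C)C)C(C)C)ccc1O[Si](C)(C)C(C)(C)C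
F10 | step 7 | 2,2-dichloro-3-{3-[(1S,2S)-1,3-bis(TBS-oxy)-1-(3-methoxy-4-TBS-oxyphenyl)propan-2-yl]-5-methoxy-4-(TIPS-oxy)benzyl}cyclobutan-1-one | COc1cc([C@@H](O[Si](C)(C)C(C)(C)C)[C@H](CO[Si](C)(C)C(C)(C)C)c2cc(CC3CC(=O)C3(Cl)Cl)cc(OC)c2O[Si](C(C)C)(C(C)C)C(C)C)ccc1O[Si](C)(C)C(C)(C)C
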